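**Retrosynthetic overview**
- Feature: the C6–C7 bond belongs both to the ten-membered carbocycle (C1–C10) and to the trans-fused α-methylene-γ-lactone (O–C6–C7–C11–C12). Opening the lactone to a C6 carbinol and a C12 methyl ester and then cutting C6–C7 leaves, on one chain, a C6 Z-enal and a C13–C11=C7 2-(methoxycarbonyl)allyl bromide.
- The O8 and O9 acyl groups go on last. Until then the 8,9-diol is a cis-acetonide, which stiffens the chain and keeps O8 from competing with O6 for C12.
- The allyl bromide comes from a C7 aldehyde (Morita–Baylis–Hillman reaction with methyl acrylate, then SN2′ bromination). The 3(2H)-furanone (O, C10, C1, C2, C3) comes from a C10-hydroxy C1≡C2–C3(=O) ynone, made from a C10 ethynyl carbinol and a Z Weinreb amide (C3–C6, C15) opened from 3-methylbutenolide.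
- C10 is set by chelation-controlled ethynylation of a C7–C10 methyl ketone. Its C8/C9 pair comes from L-arabinose through L-erythrose acetonide.
- Ring order: dioxolane (temporary), furanone, ten-membered carbocycle (key step), lactone.

Key step: step 17

**Remarks on the chemistry (assumptions)**
- Germacrane numbering is used for all intermediates.
- The aldehyde carbon of the four-carbon sugar unit becomes C10, so the L-erythro series is required. D-erythronolactone acetonide elaborated at its carbonyl carbon in the same way would give the mirror-image C8/C9 pair.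
- The O9/O10 relation of the target is threo along C1–C10–C9–C8. Osmylation of a C10=C1 methylene compound anti to the allylic O9 would be expected to give the erythro relation. C10 is therefore made by chelate-controlled addition of the C1 nucleophile to the methyl ketone.
- Carbinol centres that are erased later are carried as mixtures: C10 before its oxidation, C7 before its bromination, and the side-chain carbinol.

**Route**

Step 1
Reactants: 1 L-arabinose
Product: 2 3,4-O-isopropylidene-L-arabinopyranose (anomer mixture)
Conditions: Me2C(OMe)2, p-TsOH·H2O (cat.), DMF, rt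
Reagents that add atoms: 2,2-dimethoxypropane, COC(C)(C)OC
Why: Acid-catalysed transacetalisation takes the only cis-vicinal diol of the pyranose (O3/O4) and leaves the C1/C2 glycol free, without touching a stereocentre.

Step 2
Reactants: 2 3,4-O-isopropylidene-L-arabinopyranose
Product: 4 L-erythrose acetonide lactol (2,3-O-isopropylidene-L-erythrofuranose; anomer mixture), via formate ester 3 (not isolated)
Conditions: NaIO4, H2O, 0 °C to rt; then Na2CO3, rt
Reagents that add atoms: none
Why: Malaprade glycol cleavage cuts the C1–C2 hemiacetal glycol, carbonate saponifies the O-formate and the hydroxy aldehyde closes to the lactol, so arabinose C3 and C4 become C9 and C8 with unchanged configuration.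

Step 3
Reactants: 4 L-erythrose acetonide lactol
Product: 5 1-[(4R,5S)-5-(hydroxymethyl)-2,2-dimethyl-1,3-dioxolan-4-yl]ethanol (cis-dioxolane; C10 carbinol epimers)
Conditions: MeMgBr (3 equiv), THF, 0 °C to rt
Reagents that add atoms: methylmagnesium bromide, C[Mg]Br
Why: Grignard addition to the open aldehyde form of the lactol installs C14, and the new carbinol centre is of no consequence because step 5 erases it.

Step 4
Reactants: 5 diol
Product: 6 primary TBS ether of 5 (C7–OTBS, free C10 carbinol)
Conditions: TBSCl (1.05 equiv), imidazole, CH2Cl2, 0 °C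
Reagents that add atoms: tert-butyldimethylsilyl chloride, CC(C)(C)[Si](C)(C)Cl
Why: Sterically controlled silylation, in which the primary C7 hydroxyl reacts much faster than the secondary carbinol next to the dioxolane.

Step 5
Reactants: 6 mono-TBS ether
Product: 7 1-[(4S,5S)-5-{[(tert-butyldimethylsilyl)oxy]methyl}-2,2-dimethyl-1,3-dioxolan-4-yl]ethanone (C10 methyl ketone)
Conditions: Dess–Martin periodinane, CH2Cl2, 0 °C to rt
Reagents that add atoms: none
Why: Dess–Martin oxidation is base-free, so the ketone should form without epimerising C9, which stands cis to the C8 substituent.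

Step 6
Reactants: 7 methyl ketone
Product: 8 (2S)-2-[(4S,5S)-5-{[(tert-butyldimethylsilyl)oxy]methyl}-2,2-dimethyl-1,3-dioxolan-4-yl]but-3-yn-2-ol
Conditions: HC≡CMgBr (3 equiv), THF, −78 to −20 °C
Reagents that add atoms: ethynylmagnesium bromide, C#C[Mg]Br
Why: Chelation-controlled Grignard addition, in which magnesium bridges the C10 carbonyl oxygen and O9 and the alkynyl group (C1–C2) enters from the side of C9–H, away from C8 and its CH2OTBS arm, which gives the threo O9/O10 relation of the target (descriptor S here only because C1 ranks below C9).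

Step 7
Reactants: 9 3-methylfuran-2(5H)-one
Product: 10 (2Z)-4-hydroxy-N-methoxy-N,2-dimethylbut-2-enamide
Conditions: MeNH(OMe)·HCl, AlMe3, CH2Cl2, 0 °C to rt; crude product used at once
Reagents that add atoms: N,O-dimethylhydroxylamine hydrochloride, CNOC.Cl
Why: Aluminium-amide aminolysis of the lactone (Weinreb amidation) breaks only the acyl C–O bond, so the Z geometry of C4=C5 is inherited from the ring.

Step 8
Reactants: 10 hydroxy Weinreb amide
Product: 11 (2Z)-4-[(tert-butyldiphenylsilyl)oxy]-N-methoxy-N,2-dimethylbut-2-enamide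
Conditions: TBDPSCl, imidazole, CH2Cl2, 0 °C to rt
Reagents that add atoms: tert-butyldiphenylsilyl chloride, CC(C)(C)[Si](Cl)(c1ccccc1)c1ccccc1
Why: Standard silylation traps the Z hydroxy amide before it can relactonise, and TBDPS is chosen because it outlasts the primary TBS ether in step 11.

Step 9
Reactants: 8 ethynyl carbinol; 11 Z Weinreb amide
Product: 13 C10-hydroxy ynone (2Z,7S)-1-[(tert-butyldiphenylsilyl)oxy]-7-hydroxy-3-methyl-7-(dioxolanyl)oct-2-en-5-yn-4-one, via dilithio acetylide alkoxide 12 (not isolated)
Conditions: 8, n-BuLi (2.1 equiv), THF, −78 °C; then 11, −78 to 0 °C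
Reagents that add atoms: none
Why: Weinreb ketone synthesis, in which the lithium acetylide adds once because the chelated tetrahedral adduct survives until the quench, forming C2–C3 without touching C10 or the Z alkene.

Step 10
Reactants: 13 hydroxy ynone
Product: 15 bis-silyl furanone (8S,9S,10R), via diethylamino enone 14 (not isolated)
Conditions: Et2NH, EtOH, rt; then AcOH–H2O–THF, 0 °C to rt
Reagents that add atoms: water, O
Why: Classical amine-mediated conversion of a 4-hydroxy-2-ynone into a 3(2H)-furanone, in which Michael addition of Et2NH at C1 gives the enaminone, its C10 hydroxyl closes on the C3 carbonyl under mild acid with loss of water, and hydrolysis of the iminium ion puts the ketone on C1, none of which touches the C10–O bond or the Z alkene.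

Step 11
Reactants: 15 bis-silyl furanone
Product: 16 C7 primary alcohol (TBDPS ether at O6 retained)
Conditions: HF·pyridine, pyridine, THF, 0 °C
Reagents that add atoms: none
Why: Chemoselective fluoride-mediated desilylation, in which pyridine-buffered HF cleaves the primary TBS ether well before the bulkier TBDPS ether and leaves the acetonide alone.

Step 12
Reactants: 16 C7 alcohol
Product: 17 C7 aldehyde (4R,5S)-dioxolane-4-carbaldehyde (8R,9S,10R by priority change only)
Conditions: Dess–Martin periodinane, CH2Cl2, 0 °C to rt; used without storage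
Reagents that add atoms: none
Why: Dess–Martin oxidation is base-free, so the α-alkoxy aldehyde should keep its cis relation (C8) on the dioxolane.

Step 13
Reactants: 17 C7 aldehyde; 18 methyl acrylate
Product: 19 Morita–Baylis–Hillman adduct (C7 carbinol epimers; 8S,9S,10R)
Conditions: 18 (excess), 1,4-diazabicyclo[2.2.2]octane (0.5 equiv), MeOH (co-solvent), rt
Reagents that add atoms: none
Why: Morita–Baylis–Hillman reaction, in which the amine–acrylate zwitterion adds to the non-conjugated aldehyde to form C7–C11, and both carbinol epimers converge in step 16.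

Step 14
Reactants: 19 adduct
Product: 20 C6,C7-diol
Conditions: HF·pyridine, THF, 0 °C to rt
Reagents that add atoms: none
Why: HF-mediated desilylation is done before any bromide is present, so nothing in the molecule is open to attack by fluoride.

Step 15
Reactants: 20 diol
Product: 21 C7-hydroxy Z-enal
Conditions: TEMPO (2,2,6,6-tetramethylpiperidin-1-oxyl, cat.), (diacetoxyiodo)benzene, CH2Cl2, rt
Reagents that add atoms: none
Why: Oxoammonium (TEMPO) oxidation takes the primary allylic C6 alcohol in preference to the hindered secondary C7 carbinol and is mild enough to keep the Z geometry of C4=C5.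

Step 16
Reactants: 21 hydroxy enal
Product: 22 furanone Z-enal with the (Z)-2-(bromomethyl)enoate (8S,9S,10R)
Conditions: NBS, Me2S, CH2Cl2, 0 °C to rt
Reagents that add atoms: N-bromosuccinimide, O=C1CCC(=O)N1Br
Why: The C7 hydroxyl is activated as its alkoxysulfonium salt (Corey–Kim reagent without base) and bromide attacks C13 in the SN2′ sense, allylic strain placing C8 trans to the ester (Z bromide), under neutral conditions that spare the enal.

Step 17
Reactants: 22 bromo enal
Product: 24 bridged ten-membered C6 hydroxy ester (6R,7S,8S,9S,10R), via allylchromium dichloride 23 (not isolated)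
Conditions: CrCl2 (10 equiv), degassed THF, rt, slow addition of 22 (final ca. 1 mM); aqueous work-up
Reagents that add atoms: none
Why: Two equivalents of CrCl2 (divalent chromium) reduce the C13–Br bond in two one-electron steps to the σ-allylchromium dichloride 23 (trivalent chromium), which can interconvert its C7=C11 geometries by 1,3-metal shifts and binds the C6 aldehyde oxygen, after which the γ-carbon C7 attacks C6 in a closed six-membered SE2′ array (C6, C7, C11, C13, Cr, O) that forms C6–C7 and moves the alkene to C11=C13. The closest known reaction type is the intramolecular Nozaki–Hiyama (Barbier-type) addition of 2-(bromomethyl)acrylates to aldehydes, which has already closed ten-membered germacranolide carbocycles. The one ring closed is the carbocycle C1–C10, by a 10-exo-trig addition to C6=O (nine-membered if counted through the furanone oxygen), with C13 left outside the ring as the methylene. C6 relative to C7: the stiff bridge C9–C10–furanone–C4=C5 should force the C5–C6–C7–C8 torsion to open well beyond gauche, which a closed array allows only when C5 and C8 stand trans on it, and this is the anti adduct (Si face of C6 joined to the Re face of C7; H6 and H7 trans as the trans-lactone needs), whereas the syn adduct would need these bonds gauche or eclipsed. C7 relative to C8: the same bridge keeps the forming bond roughly anti to C8–C9, and of the two rotamers that do so only the one with C8–H rather than O8 eclipsing the fully substituted C11 is free of allylic strain, which exposes the Re face of C7 (7S). The step needs γ- over α-attack, aldehyde over C1 ketone and ring closure over oligomerisation, which the closed array, the aldehyde selectivity of organochromium reagents, and slow addition at high dilution to a chain with few free rotors (planar furanone, Z C4=C5, cis-dioxolane holding C7 and C10 close) should secure.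

Step 18
Reactants: 24 hydroxy ester
Product: 25 trans-fused 6,12-lactone acetonide (6R,7S,8S,9S,10R)
Conditions: camphorsulfonic acid (cat.), 4 Å MS, toluene, 50 °C
Reagents that add atoms: none
Why: Acid-catalysed intramolecular transesterification (lactonisation), in which only O6 can reach C12 because O8 is tied up in the acetonide, and the trans H6/H7 relation from step 17 makes the ring fusion trans.

Step 19
Reactants: 25 lactone acetonide
Product: 26 8,9-diol lactone (6R,7R,8S,9S,10R; the C7 descriptor changes by priority only)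
Conditions: TFA–H2O (9:1), CH2Cl2, 0 °C
Reagents that add atoms: none
Why: Acid hydrolysis of the acetonide, chosen because acidic medium avoids base-induced translactonisation to O8 and conjugate addition to the methylene lactone.

Step 20
Reactants: 27 tert-butyl acrylate; 28 acetaldehyde
Product: 29 tert-butyl 3-hydroxy-2-methylenebutanoate (racemic)
Conditions: 1,4-diazabicyclo[2.2.2]octane (cat.), neat, rt
Reagents that add atoms: none
Why: Morita–Baylis–Hillman reaction, whose racemic carbinol centre is erased in the next step.

Step 21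
Reactants: 29 adduct
Product: 30 tert-butyl (2Z)-2-(bromomethyl)but-2-enoate
Conditions: NBS, Me2S, CH2Cl2, 0 °C to rt
Reagents that add atoms: N-bromosuccinimide, O=C1CCC(=O)N1Br
Why: The same alkoxysulfonium activation and SN2′ bromide attack, in which allylic strain puts the methyl group trans to the ester (tiglate-type geometry).

Step 22
Reactants: 30 allyl bromide
Product: 31 tert-butyl (2E)-2-(acetoxymethyl)but-2-enoate
Conditions: KOAc, DMF, rt
Reagents that add atoms: potassium acetate, CC(=O)[O-].[K+]
Why: Direct SN2 displacement of the primary allylic bromide by acetate keeps the alkene geometry (the descriptor becomes E because CH2OAc ranks below the ester).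

Step 23
Reactants: 31 tert-butyl ester
Product: 32 (2E)-2-(acetoxymethyl)but-2-enoic acid
Conditions: TFA, CH2Cl2, 0 °C to rt
Reagents that add atoms: none
Why: Acidolysis of the tert-butyl ester (loss of isobutene) frees the acid without touching the primary acetate or the alkene.

Step 24
Reactants: 26 8,9-diol lactone; 32 side-chain acid
Product: 34 C8 ester C9 alcohol (6R,7S,8S,9S,10R), via mixed anhydride 33 (not isolated)
Conditions: 32 (1.0 equiv), 2,4,6-trichlorobenzoyl chloride, Et3N, toluene, rt; then 26, DMAP (cat.), 0 °C
Reagents that add atoms: none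
Why: Yamaguchi esterification with one equivalent of acid at low temperature should acylate the C8 hydroxyl, because the C9 hydroxyl is neopentyl-like next to the quaternary C10.

Step 25
Reactants: 34 C8 ester
Product: 35 target CNP0325609.1
Conditions: Ac2O, DMAP (cat.), pyridine, CH2Cl2, 0 °C to rt
Reagents that add atoms: acetic anhydride, CC(=O)OC(C)=O
Why: DMAP-catalysed acetylation of the remaining hindered C9 hydroxyl completes the target without affecting any stereocentre.

**Compound list**

1 | L-arabinose | O=C[C@H](O)[C@@H](O)[C@@H](O)CO | starting material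
2 | 3,4-O-isopropylidene-L-arabinopyranose (anomer mixture) | OC1[C@H](O)[C@H]2OC(C)(C)O[C@H]2CO1 | intermediate
3 | 4-O-formyl-2,3-O-isopropylidene-L-erythrose (formate ester, not isolated) | O=C[C@H]1OC(C)(C)O[C@H]1COC=O | intermediate
4 | 2,3-O-isopropylidene-L-erythrofuranose (2S,3S; anomer mixture) | OC1[C@H]2OC(C)(C)O[C@H]2CO1 | intermediate
5 | 1-[(4R,5S)-5-(hydroxymethyl)-2,2-dimethyl-1,3-dioxolan-4-yl]ethanol (carbinol epimers) | CC(O)[C@H]1OC(C)(C)O[C@H]1CO | intermediate
6 | 1-[(4R,5S)-5-{[(tert-butyldimethylsilyl)oxy]methyl}-2,2-dimethyl-1,3-dioxolan-4-yl]ethanol (carbinol epimers) | CC(O)[C@H]1OC(C)(C)O[C@H]1CO[Si](C)(C)C(C)(C)C | intermediate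
7 | 1-[(4S,5S)-5-{[(tert-butyldimethylsilyl)oxy]methyl}-2,2-dimethyl-1,3-dioxolan-4-yl]ethanone | CC(=O)[C@H]1OC(C)(C)O[C@H]1CO[Si](C)(C)C(C)(C)C | intermediate
8 | (2S)-2-[(4S,5S)-5-{[(tert-butyldimethylsilyl)oxy]methyl}-2,2-dimethyl-1,3-dioxolan-4-yl]but-3-yn-2-ol | C#C[C@](C)(O)[C@H]1OC(C)(C)O[C@H]1CO[Si](C)(C)C(C)(C)C | intermediate
9 | 3-methylfuran-2(5H)-one | CC1=CCOC1=O | starting material
10 | (2Z)-4-hydroxy-N-methoxy-N,2-dimethylbut-2-enamide | CON(C)C(=O)/C(C)=C\CO | intermediate
11 | (2Z)-4-[(tert-butyldiphenylsilyl)oxy]-N-methoxy-N,2-dimethylbut-2-enamide | CON(C)C(=O)/C(C)=C\CO[Si](c1ccccc1)(c1ccccc1)C(C)(C)C | intermediate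
12 | dilithio acetylide alkoxide of 8 (not isolated) | [Li]C#C[C@](C)(O[Li])[C@H]1OC(C)(C)O[C@H]1CO[Si](C)(C)C(C)(C)C | intermediate
13 | (2Z,7S)-1-[(tert-butyldiphenylsilyl)oxy]-7-[(4S,5S)-5-{[(tert-butyldimethylsilyl)oxy]methyl}-2,2-dimethyl-1,3-dioxolan-4-yl]-7-hydroxy-3-methyloct-2-en-5-yn-4-one | CC(C)(C)[Si](c1ccccc1)(c1ccccc1)OC/C=C(/C)C(=O)C#C[C@](C)(O)[C@H]1OC(C)(C)O[C@H]1CO[Si](C)(C)C(C)(C)C | intermediate
14 | (E)-C1-diethylamino enone from 13 (not isolated) | CC(C)(C)[Si](c1ccccc1)(c1ccccc1)OC/C=C(/C)C(=O)/C=C(/N(CC)CC)[C@](C)(O)[C@H]1OC(C)(C)O[C@H]1CO[Si](C)(C)C(C)(C)C | intermediate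
15 | (2R)-2-[(4S,5S)-5-{[(tert-butyldimethylsilyl)oxy]methyl}-2,2-dimethyl-1,3-dioxolan-4-yl]-2-methyl-5-{(2Z)-4-[(tert-butyldiphenylsilyl)oxy]but-2-en-2-yl}furan-3(2H)-one | CC(C)(C)[Si](c1ccccc1)(c1ccccc1)OC/C=C(/C)C1=CC(=O)[C@](C)(O1)[C@H]2OC(C)(C)O[C@H]2CO[Si](C)(C)C(C)(C)C | intermediate
16 | C7 alcohol: (2R)-2-[(4S,5S)-5-(hydroxymethyl)-2,2-dimethyl-1,3-dioxolan-4-yl]-2-methyl-5-{(2Z)-4-[(tert-butyldiphenylsilyl)oxy]but-2-en-2-yl}furan-3(2H)-one | CC(C)(C)[Si](c1ccccc1)(c1ccccc1)OC/C=C(/C)C1=CC(=O)[C@](C)(O1)[C@H]2OC(C)(C)O[C@H]2CO | intermediate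
17 | C7 aldehyde: (4R,5S)-5-[(2R)-furanon-2-yl]-2,2-dimethyl-1,3-dioxolane-4-carbaldehyde (furanone substituted as in 16) | CC(C)(C)[Si](c1ccccc1)(c1ccccc1)OC/C=C(/C)C1=CC(=O)[C@](C)(O1)[C@H]2OC(C)(C)O[C@H]2C=O | intermediate
18 | methyl acrylate | C=CC(=O)OC | starting material
19 | methyl 2-{hydroxy[(4S,5S)-dioxolan-4-yl]methyl}acrylate, O6-TBDPS (C7 epimers; 8S,9S,10R) | CC(C)(C)[Si](c1ccccc1)(c1ccccc1)OC/C=C(/C)C1=CC(=O)[C@](C)(O1)[C@H]2OC(C)(C)O[C@H]2C(O)C(=C)C(=O)OC | intermediate
20 | C6,C7-diol (C7 epimers; 8S,9S,10R; 4Z) | OC/C=C(/C)C1=CC(=O)[C@](C)(O1)[C@H]2OC(C)(C)O[C@H]2C(O)C(=C)C(=O)OC | intermediate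
21 | C7-hydroxy Z-enal (C7 epimers; 8S,9S,10R) | O=C/C=C(/C)C1=CC(=O)[C@](C)(O1)[C@H]2OC(C)(C)O[C@H]2C(O)C(=C)C(=O)OC | intermediate
22 | furanone Z-enal carrying the methyl (2Z)-2-(bromomethyl)acrylate at C7 (8S,9S,10R) | O=C/C=C(/C)C1=CC(=O)[C@](C)(O1)[C@H]2OC(C)(C)O[C@H]2/C=C(\CBr)C(=O)OC | intermediate
23 | C13 allylchromium dichloride (drawn with the geometry of 22; geometries interconvert; not isolated) | O=C/C=C(/C)C1=CC(=O)[C@](C)(O1)[C@H]2OC(C)(C)O[C@H]2/C=C(\C[Cr](Cl)Cl)C(=O)OC | intermediate
24 | bridged ten-membered C6 hydroxy ester with C11=C13 methylene (6R,7S,8S,9S,10R; 4Z) | O[C@@H]1/C=C(/C)C2=CC(=O)[C@](C)(O2)[C@H]3OC(C)(C)O[C@H]3[C@H]1C(=C)C(=O)OC | intermediate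
25 | trans-fused 6,12-lactone 8,9-acetonide (6R,7S,8S,9S,10R) | C=C1C(=O)O[C@@H]2/C=C(/C)C3=CC(=O)[C@](C)(O3)[C@H]4OC(C)(C)O[C@H]4[C@@H]12 | intermediate
26 | 8,9-diol lactone (6R,7R,8S,9S,10R) | C=C1C(=O)O[C@@H]2/C=C(/C)C3=CC(=O)[C@](C)(O3)[C@@H](O)[C@@H](O)[C@@H]12 | intermediate
27 | tert-butyl acrylate | C=CC(=O)OC(C)(C)C | starting material
28 | acetaldehyde | CC=O | starting material
29 | tert-butyl 3-hydroxy-2-methylenebutanoate (racemic) | C=C(C(C)O)C(=O)OC(C)(C)C | intermediate
30 | tert-butyl (2Z)-2-(bromomethyl)but-2-enoate | CC(C)(C)OC(=O)/C(=C/C)CBr | intermediate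
31 | tert-butyl (2E)-2-(acetoxymethyl)but-2-enoate | CC(C)(C)OC(=O)/C(=C/C)COC(C)=O | intermediate
32 | (2E)-2-(acetoxymethyl)but-2-enoic acid | OC(=O)/C(=C/C)COC(C)=O | intermediate
33 | mixed anhydride of 32 and 2,4,6-trichlorobenzoic acid (not isolated) | O=C(OC(=O)/C(=C/C)COC(C)=O)c1c(Cl)cc(Cl)cc1Cl | intermediate
34 | 8-O-[(2E)-2-(acetoxymethyl)but-2-enoyl] 9-alcohol (6R,7S,8S,9S,10R) | C=C1C(=O)O[C@@H]2/C=C(/C)C3=CC(=O)[C@](C)(O3)[C@@H](O)[C@@H](OC(=O)/C(=C/C)COC(C)=O)[C@@H]12 | intermediate
35 | CNP0325609.1 (6R,7S,8S,9S,10R; 4Z; side chain 2E) | C=C1C(=O)O[C@@H]2/C=C(/C)C3=CC(=O)[C@](C)(O3)[C@@H](OC(C)=O)[C@@H](OC(=O)/C(=C/C)COC(C)=O)[C@@H]12 | target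

**Step count**
- Total step count: 25.
- Longest linear sequence: 19 steps from L-arabinose (steps 1–6, 9–19, 24, 25).

**Steps most likely to fail**

Step 17.
- What may go wrong: closure of the strained bridged ring may be slower than intermolecular allylation or protonation of the allylchromium. The closed array may also give way to an open or boat-like one that adds in the syn sense and sets the C6 carbinol wrongly.
- Fallback (sets out from 22, comes back at 25): the ring is still closed with CrCl2, but the configuration at C6 is no longer asked of the addition. The syn adduct, the 6-epi hydroxy ester F1, is taken on. Its methyl ester is cleaved with Me3SnOH (1,2-dichloroethane, 60 °C) to the 6-epi hydroxy acid F2. An intramolecular Mitsunobu reaction (PPh3, DIAD, toluene, 0 °C) then lets the C12 carboxylate displace the activated O6 with inversion, which gives the trans-lactone 25.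

Step 13.
- What may go wrong: the amine-catalysed addition is slow. During that time the cis-configured α-alkoxy aldehyde can epimerise at C8, and reversible amine addition to the dienone can scramble the Z C4=C5 geometry.
- Fallback (sets out from 17, comes back at 19): the catalytic reaction is replaced by addition of a preformed vinylmetal. Hydroalumination of methyl propiolate with i-Bu2AlH in the presence of N-methylmorpholine N-oxide (THF, 0 °C) gives methyl 2-(diisobutylalumanyl)acrylate F3. This reagent adds to 17 quickly at 0 °C without any base and gives 19 after work-up.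

Step 24.
- What may go wrong: discrimination between the two cis hydroxyls may be insufficient, and the acyl group may migrate from O8 to O9 before the second acylation.
- Fallback (sets out from 26, comes back at 35): the steric difference is read out with a bulkier reagent that cannot migrate, and the acylation order is reversed. TBSCl and imidazole in DMF give the 8-O-TBS ether F4. Ac2O with DMAP gives its 9-acetate F5. HF·pyridine in THF frees the 8-hydroxy 9-acetate F6 under acidic conditions that do not move the acetate. Yamaguchi esterification of F6 with the mixed anhydride 33 then gives 35 directly.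

**Further compounds**

F1 | step 17 | 6-epi hydroxy ester (6S,7S,8S,9S,10R) | O[C@H]1/C=C(/C)C2=CC(=O)[C@](C)(O2)[C@H]3OC(C)(C)O[C@H]3[C@H]1C(=C)C(=O)OC
F2 | step 17 | 6-epi hydroxy acid | O[C@H]1/C=C(/C)C2=CC(=O)[C@](C)(O2)[C@H]3OC(C)(C)O[C@H]3[C@H]1C(=C)C(=O)O
F3 | step 13 | methyl 2-(diisobutylalumanyl)acrylate | C=C([Al](CC(C)C)CC(C)C)C(=O)OC
F4 | step 24 | 8-O-TBS ether of 26 | C=C1C(=O)O[C@@H]2/C=C(/C)C3=CC(=O)[C@](C)(O3)[C@@H](O)[C@@H](O[Si](C)(C)C(C)(C)C)[C@@H]12
F5 | step 24 | 9-acetate 8-O-TBS ether | C=C1C(=O)O[C@@H]2/C=C(/C)C3=CC(=O)[C@](C)(O3)[C@@H](OC(C)=O)[C@@H](O[Si](C)(C)C(C)(C)C)[C@@H]12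
F6 | step 24 | 8-hydroxy 9-acetate | C=C1C(=O)O[C@@H]2/C=C(/C)C3=CC(=O)[C@](C)(O3)[C@@H](OC(C)=O)[C@@H](O)[C@@H]12
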